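**Retrosynthetic overview**
1. Target 16 ⇐ two late acylations (C8 methacrylate, then C9 acetate) of diol 14 ⇐ acetonide-protected macrocycle 13.
2. 13 ⇐ C6–C7 disconnection: intramolecular chromium-mediated allylation/lactonization of enal–allylic bromide 11, which closes the ten-membered carbocycle and the α-methylene lactone together (last rings formed).
3. 11 ⇐ Morita–Baylis–Hillman reaction and bromide transposition at the C7 aldehyde of furanone 7 (C11–C13 from methyl acrylate).
4. Furanone ring of 7 (first ring formed) ⇐ gold-triggered 5-endo cyclization with 1,2-shift of C9 from C1 to C10 in α-hydroxy ketone 6; this creates the quaternary C10.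
5. 6 ⇐ ynone 4 + acetyl anion equivalent; 4 ⇐ enynol 1 + L-erythronolactone acetonide 2 (source of C7–C9 and of the C8/C9 configuration).

Assumption: 1 and 2 are bought as such (the acetonide of 2 is a protecting group on L-erythronolactone); TBS = tert-butyldimethylsilyl; positions follow germacrane numbering (C1 ketone, C2=C3 furanone alkene, C4(C15)=C5, C6 lactone CH–O, C7, C8 methacrylate carbon, C9 acetate carbon, C10 quaternary C–O bearing C14, C11=C13, C12 lactone C=O).

**Step 1**
Reactants: 1 (Z)-3-methylpent-2-en-4-yn-1-ol; 2 2,3-O-isopropylidene-L-erythronolactone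
Product: 4 bis-TBS ynone (Z)-6-(TBSO)-1-[(4S,5S)-5-(TBSOCH2)-2,2-dimethyl-1,3-dioxolan-4-yl]-4-methylhex-4-en-2-yn-1-one, via lithium hemiketal alkoxide 3 (not isolated)
Conditions: n-BuLi (2.05 equiv), THF, −78 → −20 °C; 2 (1.1 equiv), −78 °C; TBSCl (2.5 equiv), DMPU, −78 → 23 °C
Reagents that add atoms: tert-butyldimethylsilyl chloride, CC(C)(C)[Si](C)(C)Cl
Why: The dilithio alkoxide–acetylide of 1 adds once to the lactone carbonyl (acetylide addition to a lactone; the tetrahedral hemiketal alkoxide 3 blocks over-addition), and on warming TBSCl traps the primary alkoxide of the ring-opened form and the allylic alkoxide, so C8 and C9 come unchanged from the chiral pool.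

**Step 2**
Reactants: 4 bis-TBS ynone
Product: 6 α-hydroxy ketone (3S,6Z)-8-(TBSO)-3-[(4S,5S)-5-(TBSOCH2)-2,2-dimethyl-1,3-dioxolan-4-yl]-3-hydroxy-6-methyloct-6-en-4-yn-2-one, via enol ether carbinol 5 (not isolated)
Conditions: ethyl vinyl ether, t-BuLi, THF, −78 → 0 °C; 4, −78 °C; then 0.5 M aq. HCl, THF, 0 °C (brief)
Reagents that add atoms: 1-ethoxyvinyllithium, [Li]C(=C)OCC (made from ethyl vinyl ether, C=COCC); water, O
Why: The acyl anion equivalent 1-ethoxyvinyllithium adds 1,2 to the ynone under Felkin–Anh control (non-chelating lithium in THF, attack anti to the dioxolane C9–O bond), which sets the tertiary carbinol C1 as S, and dilute acid then hydrolyses the enol ether to the methyl ketone.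

**Step 3**
Reactants: 6 α-hydroxy ketone
Product: 7 furanone (2S)-5-[(Z)-4-(TBSO)but-2-en-2-yl]-2-[(4S,5S)-5-(TBSOCH2)-2,2-dimethyl-1,3-dioxolan-4-yl]-2-methylfuran-3(2H)-one
Conditions: Ph3PAuNTf2 (5 mol %), CH2Cl2, 0 → 23 °C
Reagents that add atoms: none
Why: Proposed new method: monovalent gold activates the alkyne, the acetyl oxygen closes 5-endo-dig onto C3 to give a furanylium ion (oxocarbenium at C10), and an α-ketol-type suprafacial 1,2-shift of the dioxolanyl carbon C9 from C1 to C10 (retention at C9, C1 becoming the ketone) followed by protodeauration transfers the C1 configuration to the new quaternary C10 (S); the closest known reaction is the gold- or platinum-catalysed heterocyclization/1,2-alkyl shift of 2-hydroxy-2-alkynyl ketones, proposed here for an α-alkoxyalkyl migrating group, a 1,3-enyne and transfer of chirality.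

**Step 4**
Reactants: 7 furanone
Product: 8 diol (2S)-5-[(Z)-4-hydroxybut-2-en-2-yl]-2-[(4S,5S)-5-(hydroxymethyl)-2,2-dimethyl-1,3-dioxolan-4-yl]-2-methylfuran-3(2H)-one
Conditions: HF·pyridine, pyridine, THF, 0 → 23 °C
Reagents that add atoms: none
Why: Buffered fluoride cleaves both primary silyl ethers (desilylation) while the acetonide and the furanone are stable.

**Step 5**
Reactants: 8 diol
Product: 9 dialdehyde (4R,5S)-2,2-dimethyl-5-{(2S)-2-methyl-3-oxo-5-[(Z)-4-oxobut-2-en-2-yl]-2,3-dihydrofuran-2-yl}-1,3-dioxolane-4-carbaldehyde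
Conditions: PhI(OAc)2 (2.4 equiv), TEMPO (20 mol %), CH2Cl2, 23 °C
Reagents that add atoms: none
Why: The TEMPO/PhI(OAc)2 oxidation converts both primary alcohols into aldehydes under near-neutral conditions that preserve the Z-enal geometry and the α-alkoxy stereocentre C8.

**Step 6**
Reactants: 9 dialdehyde
Product: 10 Morita–Baylis–Hillman adduct methyl 2-{hydroxy[(4S,5S)-2,2-dimethyl-5-{(2S)-2-methyl-3-oxo-5-[(Z)-4-oxobut-2-en-2-yl]-2,3-dihydrofuran-2-yl}-1,3-dioxolan-4-yl]methyl}prop-2-enoate (both C7 epimers)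
Conditions: methyl acrylate (10 equiv), DABCO (0.3 equiv), MeOH, 23 °C
Reagents that add atoms: methyl acrylate, C=CC(=O)OC
Why: The Morita–Baylis–Hillman reaction is chemoselective for the electrophilic α-alkoxy aldehyde over the β,β-disubstituted cross-conjugated enal, and the new C7 carbinol needs no control because it is erased in step 7.

**Step 7**
Reactants: 10 Morita–Baylis–Hillman adduct
Product: 11 allylic bromide methyl (Z)-2-(bromomethyl)-3-[(4S,5S)-2,2-dimethyl-5-{(2S)-2-methyl-3-oxo-5-[(Z)-4-oxobut-2-en-2-yl]-2,3-dihydrofuran-2-yl}-1,3-dioxolan-4-yl]prop-2-enoate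
Conditions: NBS, Me2S, CH2Cl2, −20 → 23 °C
Reagents that add atoms: N-bromosuccinimide, O=C1CCC(=O)N1Br
Why: Corey–Kim-type activation of the allylic alcohol is followed by SN2' delivery of bromide to C13, so both C7 epimers converge on the conjugated (Z)-2-(bromomethyl)enoate.

**Step 8**
Reactants: 11 allylic bromide
Product: 13 acetonide-protected macrocyclic lactone (target skeleton with C8–O and C9–O joined as an isopropylidene acetal; C6 C7 C8 C9 C10 as in the target), via seco hydroxy ester 12 (not isolated)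
Conditions: CrCl2 (8 equiv), THF/DMF (4:1), 23 °C, slow addition to 2 mM; aq. NH4Cl
Reagents that add atoms: none
Why: Divalent chromium converts the bromide into an allylchromium that adds through C7 to the Z-enal in a chair-like transition state (intramolecular Nozaki–Hiyama, Barbier-type allylation; anti addition gives the trans-fused lactone after in situ lactonization), and the C8 stereocentre with the rigid furanone–dioxolane segment fixes the enal face so that C6 (R) and C7 (S) are set.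

**Step 9**
Reactants: 13 acetonide-protected macrocyclic lactone
Product: 14 8,9-diol (8,9-dihydroxy-1-oxo-3,10-epoxygermacra-2,4,11(13)-trien-12,6-olide; stereocentres as in the target)
Conditions: TFA/H2O (9:1), CH2Cl2, 0 °C
Reagents that add atoms: none
Why: Acid hydrolysis of the isopropylidene acetal frees both secondary hydroxyls without touching the α-methylene lactone or the furanone.

**Step 10**
Reactants: 14 8,9-diol
Product: 15 8-O-methacryloyl-9-hydroxy compound
Conditions: methacryloyl chloride (1.1 equiv), Et3N, DMAP (cat.), CH2Cl2, −78 → −40 °C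
Reagents that add atoms: methacryloyl chloride, C=C(C)C(Cl)=O
Why: DMAP-catalysed acylation at low temperature selects the C8 hydroxyl because the C9 hydroxyl is neopentyl-like, flanked by the fully substituted C10.

**Step 11**
Reactants: 15 8-O-methacryloyl-9-hydroxy compound
Product: 16 target (4Z,6R,7S,8S,9S,10S)-9-acetoxy-8-(methacryloyloxy)-1-oxo-3,10-epoxygermacra-2,4,11(13)-trien-12,6-olide
Conditions: Ac2O, pyridine, DMAP (cat.), 23 °C
Reagents that add atoms: acetic anhydride, CC(=O)OC(C)=O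
Why: Forcing DMAP-catalysed acetylation esterifies the remaining hindered C9 hydroxyl and creates no new stereocentre.

**Compound list**
1 | (Z)-3-methylpent-2-en-4-yn-1-ol | C#C/C(C)=C\CO | starting material
2 | 2,3-O-isopropylidene-L-erythronolactone, (3aS,6aS)-2,2-dimethyldihydrofuro[3,4-d][1,3]dioxol-4(3aH)-one | O=C1OC[C@@H]2OC(C)(C)O[C@H]12 | starting material
3 | dilithium alkoxide of the lactol (3aS,6aS)-4-[(Z)-5-hydroxy-3-methylpent-3-en-1-yn-1-yl]-2,2-dimethyltetrahydrofuro[3,4-d][1,3]dioxol-4-ol (anomeric centre undefined; not isolated) | [Li+].[Li+].[O-]C/C=C(/C)C#CC1([O-])OC[C@@H]2OC(C)(C)O[C@H]12 | intermediate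
4 | (Z)-6-[(tert-butyldimethylsilyl)oxy]-1-[(4S,5S)-5-{[(tert-butyldimethylsilyl)oxy]methyl}-2,2-dimethyl-1,3-dioxolan-4-yl]-4-methylhex-4-en-2-yn-1-one | CC(C)(C)[Si](C)(C)OC/C=C(/C)C#CC(=O)[C@H]1OC(C)(C)O[C@H]1CO[Si](C)(C)C(C)(C)C | intermediate
5 | (3S,6Z)-8-[(tert-butyldimethylsilyl)oxy]-3-[(4S,5S)-5-{[(tert-butyldimethylsilyl)oxy]methyl}-2,2-dimethyl-1,3-dioxolan-4-yl]-2-ethoxy-6-methylocta-1,6-dien-4-yn-3-ol (not isolated) | CC(C)(C)[Si](C)(C)OC/C=C(/C)C#C[C@@](O)(C(=C)OCC)[C@H]1OC(C)(C)O[C@H]1CO[Si](C)(C)C(C)(C)C | intermediate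
6 | (3S,6Z)-8-[(tert-butyldimethylsilyl)oxy]-3-[(4S,5S)-5-{[(tert-butyldimethylsilyl)oxy]methyl}-2,2-dimethyl-1,3-dioxolan-4-yl]-3-hydroxy-6-methyloct-6-en-4-yn-2-one | CC(C)(C)[Si](C)(C)OC/C=C(/C)C#C[C@@](O)(C(C)=O)[C@H]1OC(C)(C)O[C@H]1CO[Si](C)(C)C(C)(C)C | intermediate
7 | (2S)-5-[(Z)-4-{[tert-butyldimethylsilyl]oxy}but-2-en-2-yl]-2-[(4S,5S)-5-{[(tert-butyldimethylsilyl)oxy]methyl}-2,2-dimethyl-1,3-dioxolan-4-yl]-2-methylfuran-3(2H)-one | CC(C)(C)[Si](C)(C)OC/C=C(/C)C1=CC(=O)[C@@](C)(O1)[C@H]1OC(C)(C)O[C@H]1CO[Si](C)(C)C(C)(C)C | intermediate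
8 | (2S)-5-[(Z)-4-hydroxybut-2-en-2-yl]-2-[(4S,5S)-5-(hydroxymethyl)-2,2-dimethyl-1,3-dioxolan-4-yl]-2-methylfuran-3(2H)-one | OC/C=C(/C)C1=CC(=O)[C@@](C)(O1)[C@H]1OC(C)(C)O[C@H]1CO | intermediate
9 | (4R,5S)-2,2-dimethyl-5-{(2S)-2-methyl-3-oxo-5-[(Z)-4-oxobut-2-en-2-yl]-2,3-dihydrofuran-2-yl}-1,3-dioxolane-4-carbaldehyde | O=C/C=C(/C)C1=CC(=O)[C@@](C)(O1)[C@H]1OC(C)(C)O[C@H]1C=O | intermediate
10 | methyl 2-{hydroxy[(4S,5S)-2,2-dimethyl-5-{(2S)-2-methyl-3-oxo-5-[(Z)-4-oxobut-2-en-2-yl]-2,3-dihydrofuran-2-yl}-1,3-dioxolan-4-yl]methyl}prop-2-enoate (C7 epimers) | O=C/C=C(/C)C1=CC(=O)[C@@](C)(O1)[C@H]1OC(C)(C)O[C@H]1C(O)C(=C)C(=O)OC | intermediate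
11 | methyl (Z)-2-(bromomethyl)-3-[(4S,5S)-2,2-dimethyl-5-{(2S)-2-methyl-3-oxo-5-[(Z)-4-oxobut-2-en-2-yl]-2,3-dihydrofuran-2-yl}-1,3-dioxolan-4-yl]prop-2-enoate | O=C/C=C(/C)C1=CC(=O)[C@@](C)(O1)[C@H]1OC(C)(C)O[C@H]1/C=C(\CBr)C(=O)OC | intermediate
12 | seco hydroxy ester: ten-membered carbocycle closed by the C6–C7 bond, free C6–OH, C12 methyl ester, 8,9-acetonide; stereocentres as in 13 (formed as its chromium alkoxide; not isolated) | CC1(C)O[C@H]2[C@@H](C(=C)C(=O)OC)[C@H](O)/C=C(/C)C3=CC(=O)[C@@](C)(O3)[C@H]2O1 | intermediate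
13 | 8,9-O-isopropylidene-8,9-dihydroxy-1-oxo-3,10-epoxygermacra-2,4(Z),11(13)-trien-12,6-olide; C6, C7, C8, C9, C10 as in the target | CC1(C)O[C@H]2[C@H]3C(=C)C(=O)O[C@@H]3/C=C(/C)C3=CC(=O)[C@@](C)(O3)[C@H]2O1 | intermediate
14 | 8,9-dihydroxy-1-oxo-3,10-epoxygermacra-2,4(Z),11(13)-trien-12,6-olide; stereocentres as in the target | O[C@H]1[C@H]2C(=C)C(=O)O[C@@H]2/C=C(/C)C2=CC(=O)[C@@](C)(O2)[C@H]1O | intermediate
15 | 9-hydroxy-8-(methacryloyloxy)-1-oxo-3,10-epoxygermacra-2,4(Z),11(13)-trien-12,6-olide; stereocentres as in the target | C=C(C)C(=O)O[C@H]1[C@H]2C(=C)C(=O)O[C@@H]2/C=C(/C)C2=CC(=O)[C@@](C)(O2)[C@H]1O | intermediate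
16 | (4Z,6R,7S,8S,9S,10S)-9-acetoxy-8-(methacryloyloxy)-1-oxo-3,10-epoxygermacra-2,4,11(13)-trien-12,6-olide (CNP0365569.2) | C=C(C)C(=O)O[C@H]1[C@H]2C(=C)C(=O)O[C@@H]2/C=C(/C)C2=CC(=O)[C@@](C)(O2)[C@H]1OC(C)=O | target

**Step count**
Total steps: 11. Longest linear sequence: 11 steps (1 and 2 → 16).

**Steps most likely to fail**

Step 3 (the new gold-triggered cyclization/1,2-shift). The dioxolanyl carbon may migrate slowly, or the C1–C9 bond may ionize to a dioxolanyl oxocarbenium ion and a 3-hydroxyfuran that recombine with loss of configuration at C9 and C10. The fallback uses only known chemistry, sets out from lactone 2 and returns to the route at furanone 7. MeLi addition to 2 followed by a TBSCl quench gives the methyl ketone 1-[(4S,5S)-5-(TBSOCH2)-2,2-dimethyl-1,3-dioxolan-4-yl]ethan-1-one F3. Felkin–Anh addition of vinyllithium in THF at −78 °C gives the tertiary allylic alcohol (2R)-2-[(4S,5S)-5-(TBSOCH2)-2,2-dimethyl-1,3-dioxolan-4-yl]but-3-en-2-ol F4, which already carries the C10 configuration. Ozonolysis (O3, then Me2S) gives the α-hydroxy aldehyde F5. Two equivalents of the lithium acetylide of the silyl ether of 1 (F2, described under step 2) give the propargylic diol F6 as C1 epimers. MnO2 oxidizes only the secondary propargylic alcohol to give the γ-hydroxy ynone F7. The established 5-endo cyclization of γ-hydroxy ynones (Et2NH in EtOH, or Ph3PAuNTf2) then closes the furanone to 7 without any skeletal shift.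

Step 8 (macrocyclization). The cis-fused dioxolane may hold the chain in a conformation that disfavors ring closure or gives the wrong C6/C7 diastereomer. The fallback moves deprotection and both acylations before ring closure; it sets out from bromide 11 and returns at the target 16. TFA/H2O removes the acetonide to give the diol bromide F8. Methacryloyl chloride with 2,6-lutidine at −40 °C (no nucleophilic amine, so the allylic bromide survives) acylates the less hindered allylic C8 hydroxyl to give the mono-methacrylate F9. Ac2O with catalytic Sc(OTf)3 acetylates the neopentyl-like C9 hydroxyl to give the diester bromide F10. CrCl2-mediated cyclization and lactonization of the unconstrained F10 then gives 16 directly. This also removes the need for regioselective acylation on the macrocycle, but 1,4-elimination of the C8 acyloxy group from the allylchromium is a possible side reaction.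

Step 2 (facial selectivity at C1). If the ynone reacts through a chelate instead of the Felkin–Anh mode, the C1 epimer forms and would end up as the C10 epimer. The fallback reverses the order in which the two carbon groups are introduced, so that chelation gives the required isomer; it sets out from lactone 2 and returns at enol ether 5. 1-Ethoxyvinyllithium adds to 2 and a TBSCl quench gives the 2-ethoxy enone 1-[(4S,5S)-5-(TBSOCH2)-2,2-dimethyl-1,3-dioxolan-4-yl]-2-ethoxyprop-2-en-1-one F1. Enynol 1 is silylated (TBSCl, imidazole) to the silyl ether (Z)-tert-butyldimethyl[(3-methylpent-2-en-4-yn-1-yl)oxy]silane F2. The bromomagnesium acetylide of F2 is added to F1 in CH2Cl2/Et2O with MgBr2·OEt2, under Cram-chelate control (magnesium bridging the ketone and the C9 dioxolane oxygen, attack past the C9 hydrogen). This gives 5, which is hydrolysed to 6 as in step 2.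

**Further compounds**
F1 | step 2 | 1-[(4S,5S)-5-{[(tert-butyldimethylsilyl)oxy]methyl}-2,2-dimethyl-1,3-dioxolan-4-yl]-2-ethoxyprop-2-en-1-one | C=C(OCC)C(=O)[C@H]1OC(C)(C)O[C@H]1CO[Si](C)(C)C(C)(C)C
F2 | step 2 | (Z)-tert-butyldimethyl[(3-methylpent-2-en-4-yn-1-yl)oxy]silane | CC(C)(C)[Si](C)(C)OC/C=C(/C)C#C
F3 | step 3 | 1-[(4S,5S)-5-{[(tert-butyldimethylsilyl)oxy]methyl}-2,2-dimethyl-1,3-dioxolan-4-yl]ethan-1-one | CC(=O)[C@H]1OC(C)(C)O[C@H]1CO[Si](C)(C)C(C)(C)C
F4 | step 3 | (2R)-2-[(4S,5S)-5-{[(tert-butyldimethylsilyl)oxy]methyl}-2,2-dimethyl-1,3-dioxolan-4-yl]but-3-en-2-ol | C=C[C@@](C)(O)[C@H]1OC(C)(C)O[C@H]1CO[Si](C)(C)C(C)(C)C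
F5 | step 3 | (2S)-2-[(4S,5S)-5-{[(tert-butyldimethylsilyl)oxy]methyl}-2,2-dimethyl-1,3-dioxolan-4-yl]-2-hydroxypropanal | O=C[C@@](C)(O)[C@H]1OC(C)(C)O[C@H]1CO[Si](C)(C)C(C)(C)C
F6 | step 3 | (6Z)-8-[(tert-butyldimethylsilyl)oxy]-2-[(4S,5S)-5-{[(tert-butyldimethylsilyl)oxy]methyl}-2,2-dimethyl-1,3-dioxolan-4-yl]-6-methyloct-6-en-4-yne-2,3-diol (C10 as in 7, C1 epimers) | CC(C)(C)[Si](C)(C)OC/C=C(/C)C#CC(O)[C@@](C)(O)[C@H]1OC(C)(C)O[C@H]1CO[Si](C)(C)C(C)(C)C
F7 | step 3 | (2S,6Z)-8-[(tert-butyldimethylsilyl)oxy]-2-[(4S,5S)-5-{[(tert-butyldimethylsilyl)oxy]methyl}-2,2-dimethyl-1,3-dioxolan-4-yl]-2-hydroxy-6-methyloct-6-en-4-yn-3-one | CC(C)(C)[Si](C)(C)OC/C=C(/C)C#CC(=O)[C@@](C)(O)[C@H]1OC(C)(C)O[C@H]1CO[Si](C)(C)C(C)(C)C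
F8 | step 8 | diol bromide: 11 without the acetonide (free C8 and C9 hydroxyls) | O=C/C=C(/C)C1=CC(=O)[C@@](C)(O1)[C@@H](O)[C@@H](O)/C=C(\CBr)C(=O)OC
F9 | step 8 | 8-O-methacryloyl derivative of the diol bromide | O=C/C=C(/C)C1=CC(=O)[C@@](C)(O1)[C@@H](O)[C@@H](OC(=O)C(C)=C)/C=C(\CBr)C(=O)OC
F10 | step 8 | 9-O-acetyl-8-O-methacryloyl derivative of the diol bromide | O=C/C=C(/C)C1=CC(=O)[C@@](C)(O1)[C@@H](OC(C)=O)[C@@H](OC(=O)C(C)=C)/C=C(\CBr)C(=O)OC
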